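**Retrosynthetic overview**
- Feature: the C1–C3 terminus is an E-trisubstituted enoate whose C3 methyl and C1 carboxyl lie cis across C2=C3. That pattern results when CH3 and a metal add syn to a terminal C2≡C3 alkyne and the C2–metal bond is then carboxylated.
- Key disconnection: C3–CH3 and C1–C2. This leads back to a (4Z)-enyne spanning C2–C15 with a silyl/PMB-protected head, Me3Al and ethyl chloroformate.
- The enyne is cut at four bonds: C12–C13 (Evans syn aldol, sets C12 and C13), C2–C3 (Colvin homologation of a Z-enal), C8–C9 (copper-catalysed Grignard–tosylate coupling), and C5–C6 (Negishi coupling of a Roche-ester zinc reagent carrying C7 with a Z-alkenyl iodide from but-2-yn-1-ol).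
- Ring order: the only ring is the oxirane O–C4–C5. It is closed after the key step by a chiral dioxirane on the distal 4Z alkene. The head is then unmasked (PMB off, C14 to the acid, desilylation, saponification).

Key step: step 17

Remark on numbering: C1 enoate carboxyl, C2=C3 enoate alkene, C4/C5 oxirane carbons, C7 methyl-bearing centre, C12 carbinol, C13 branch point, C14 second carboxyl, C15 hydroxymethyl carbon. The SMILES reads as (2E,4S,5R,7S,12R,13R), with C3 and C6 cis on the oxirane, so a 4Z alkene is required.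

Assumption: the L-series Shi ketone (1,2:4,5-di-O-isopropylidene-β-L-erythro-2,3-hexodiulo-2,6-pyranose) is taken as a purchasable catalyst; it is otherwise made from L-sorbose.

**Step 1**
Reactants: 1 but-2-yn-1-ol
Product: 3 (Z)-3-iodobut-2-en-1-ol, via cyclic alkenylaluminate 2 (not isolated)
Conditions: NaAlH2(OCH2CH2OMe)2, Et2O, 0 °C → rt; EtOAc; then I2, THF, −78 → 0 °C
Reagents that add atoms: iodine, II
Why: Hydroxyl-directed trans-hydroalumination of the propargylic alcohol puts hydride on C4 and ties aluminium to C5 in a five-membered alkoxyaluminate, and iodinolysis with retention should give only the Z-iodide that later fixes the C4=C5 geometry.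

**Step 2**
Reactants: 3 (Z)-3-iodobut-2-en-1-ol
Product: 4 (Z)-tert-butyl[(3-iodobut-2-en-1-yl)oxy]dimethylsilane
Conditions: TBSCl, imidazole, CH2Cl2, 0 °C → rt
Reagents that add atoms: tert-butyldimethylsilyl chloride, CC(C)(C)[Si](C)(C)Cl
Why: Imidazole-promoted O-silylation masks the acidic hydroxyl before the organozinc, hydride and Grignard steps and does not touch the alkenyl iodide.

**Step 3**
Reactants: 5 methyl (R)-3-hydroxy-2-methylpropanoate
Product: 6 methyl (S)-3-iodo-2-methylpropanoate
Conditions: I2, PPh3, imidazole, CH2Cl2, 0 °C → rt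
Reagents that add atoms: iodine, II
Why: Appel-type iodination substitutes only at the primary carbinol carbon (the future C6), so the C7 centre is untouched and its label changes from R to S through CIP ranking alone.

**Step 4**
Reactants: 6 methyl (S)-3-iodo-2-methylpropanoate; 4 (Z)-tert-butyl[(3-iodobut-2-en-1-yl)oxy]dimethylsilane
Product: 8 methyl (2R,4Z)-6-[(tert-butyldimethylsilyl)oxy]-2,4-dimethylhex-4-enoate, via alkylzinc iodide 7 (not isolated)
Conditions: Zn dust (BrCH2CH2Br, Me3SiCl activation), THF/DMA, 40 °C; then 4, PdCl2(dppf) (5 mol %), rt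
Reagents that add atoms: none
Why: Zinc insertion gives a β-zincio ester whose stereocentre bears no metal, and the Negishi sp3–sp2 coupling forms C5–C6 with retention of the alkenyl iodide geometry, the wide-bite-angle diphosphine favouring reductive elimination over β-hydride loss.

**Step 5**
Reactants: 8 methyl (2R,4Z)-6-[(tert-butyldimethylsilyl)oxy]-2,4-dimethylhex-4-enoate
Product: 9 (2R,4Z)-6-[(tert-butyldimethylsilyl)oxy]-2,4-dimethylhex-4-en-1-ol
Conditions: LiAlH4, Et2O, 0 °C
Reagents that add atoms: none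
Why: Hydride reduction of the ester to the primary alcohol (C8) is fast at 0 °C and leaves the silyl ether, the alkene and the α-centre unchanged.

**Step 6**
Reactants: 9 (2R,4Z)-6-[(tert-butyldimethylsilyl)oxy]-2,4-dimethylhex-4-en-1-ol
Product: 10 (2R,4Z)-6-[(tert-butyldimethylsilyl)oxy]-2,4-dimethylhex-4-en-1-yl 4-methylbenzenesulfonate
Conditions: TsCl, Et3N, 4-(dimethylamino)pyridine (cat.), CH2Cl2, 0 °C → rt
Reagents that add atoms: 4-toluenesulfonyl chloride, Cc1ccc(cc1)S(=O)(=O)Cl
Why: Sulfonylation of the primary alcohol installs the leaving group at C8 that copper-catalysed Grignard couplings handle best.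

**Step 7**
Reactants: 11 2-(3-chloropropyl)-1,3-dioxolane; 10 (2R,4Z)-6-[(tert-butyldimethylsilyl)oxy]-2,4-dimethylhex-4-en-1-yl 4-methylbenzenesulfonate
Product: 13 tert-butyl{[(2Z,5S)-9-(1,3-dioxolan-2-yl)-3,5-dimethylnon-2-en-1-yl]oxy}dimethylsilane, via acetal Grignard reagent 12 (not isolated)
Conditions: Mg turnings (BrCH2CH2Br activation), THF, reflux; then 10, Li2CuCl4 (5 mol %), THF, −20 °C → rt
Reagents that add atoms: none
Why: Copper-catalysed sp3–sp3 cross-coupling of a Grignard reagent with a β-branched primary tosylate forms C8–C9, brings in C12 already at the aldehyde oxidation level as its dioxolane, and spares the allylic silyl ether, which is a poor leaving group.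

**Step 8**
Reactants: 13 tert-butyl{[(2Z,5S)-9-(1,3-dioxolan-2-yl)-3,5-dimethylnon-2-en-1-yl]oxy}dimethylsilane
Product: 14 (2Z,5S)-9-(1,3-dioxolan-2-yl)-3,5-dimethylnon-2-en-1-ol
Conditions: Bu4NF, THF, 0 °C → rt
Reagents that add atoms: none
Why: Fluoride desilylation is fully orthogonal to the dioxolane, so the C3 hydroxyl is freed while no other silyl group is yet in the molecule.

**Step 9**
Reactants: 14 (2Z,5S)-9-(1,3-dioxolan-2-yl)-3,5-dimethylnon-2-en-1-ol
Product: 15 (2Z,5S)-9-(1,3-dioxolan-2-yl)-3,5-dimethylnon-2-enal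
Conditions: 2,2,6,6-tetramethylpiperidin-1-oxyl (TEMPO, 10 mol %), PhI(OAc)2, MeCN/aq. NaH2PO4–Na2HPO4 buffer (pH 7), 0 °C; used crude
Reagents that add atoms: none
Why: Oxoammonium oxidation under buffered, near-neutral conditions is the established way to take Z-allylic alcohols of the nerol type to Z-enals without geometric isomerisation.

**Step 10**
Reactants: 15 (2Z,5S)-9-(1,3-dioxolan-2-yl)-3,5-dimethylnon-2-enal; 16 (trimethylsilyl)diazomethane
Product: 18 2-[(5S,7Z)-5,7-dimethyldec-7-en-9-yn-1-yl]-1,3-dioxolane, via lithio(trimethylsilyl)diazomethane 17 (not isolated)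
Conditions: 16, n-BuLi, THF, −78 °C; then 15, −78 → 0 °C
Reagents that add atoms: (trimethylsilyl)diazomethane 16, C[Si](C)(C)C=[N+]=[N-]
Why: In the Colvin rearrangement, 1,2-addition at −78 °C, Peterson-type loss of silanolate, loss of N2 and a 1,2-hydride shift of the alkylidene carbene deliver the terminal alkyne (C2), and no protic nucleophilic medium is present that could add to or isomerise the enal.

**Step 11**
Reactants: 18 2-[(5S,7Z)-5,7-dimethyldec-7-en-9-yn-1-yl]-1,3-dioxolane
Product: 19 (6S,8Z)-6,8-dimethylundec-8-en-10-ynal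
Conditions: 1 M aq. HCl, THF, rt
Reagents that add atoms: water, O
Why: Acid-catalysed acetal hydrolysis frees the C12 aldehyde, and the conjugated enyne is too weakly basic to be protonated by dilute aqueous acid.

**Step 12**
Reactants: 20 3-[(4-methoxybenzyl)oxy]propan-1-ol
Product: 21 3-[(4-methoxybenzyl)oxy]propanoic acid
Conditions: 2,2,6,6-tetramethylpiperidin-1-oxyl (TEMPO, 20 mol %), PhI(OAc)2 (2.2 equiv), MeCN/H2O, rt
Reagents that add atoms: water, O
Why: Oxoammonium oxidation in aqueous medium runs through the aldehyde hydrate to the acid and tolerates the electron-rich benzyl ether.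

**Step 13**
Reactants: 21 3-[(4-methoxybenzyl)oxy]propanoic acid; 22 (S)-4-benzyloxazolidin-2-one
Product: 24 (S)-4-benzyl-3-{3-[(4-methoxybenzyl)oxy]propanoyl}oxazolidin-2-one, via mixed pivalic anhydride 23 (not isolated)
Conditions: t-BuCOCl, Et3N, THF, −20 → 0 °C; then LiCl, 22, rt
Reagents that add atoms: none
Why: Mixed-anhydride N-acylation with LiCl activation needs no strong base, so the β-alkoxy acyl unit is never exposed to conditions that favour elimination.

**Step 14**
Reactants: 24 (S)-4-benzyl-3-{3-[(4-methoxybenzyl)oxy]propanoyl}oxazolidin-2-one; 19 (6S,8Z)-6,8-dimethylundec-8-en-10-ynal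
Product: 27 (4S)-4-benzyl-3-[(2S,3R,8S,10Z)-3-hydroxy-2-{[(4-methoxybenzyl)oxy]methyl}-8,10-dimethyltridec-10-en-12-ynoyl]oxazolidin-2-one, via Z-dibutylboron enolate 25 (not isolated), via dibutylboron aldolate 26 (not isolated)
Conditions: Bu2BOTf, Et3N, CH2Cl2, −78 → 0 °C, recool to −78 °C; 19, −78 → 0 °C; then pH 7 NaH2PO4–Na2HPO4 buffer, MeOH, 30% H2O2, 0 °C
Reagents that add atoms: none
Why: In this Evans syn aldol, soft enolisation gives the covalent Z-boron enolate (a poor donor for β-alkoxide loss) and the chair Zimmerman–Traxler transition state, with the aldehyde on the face away from the benzyl group, sets C12 as R and C13 with the CH2OPMB arm syn to the hydroxyl, which is the arrangement that becomes 13R once that arm is the carboxyl.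

**Step 15**
Reactants: 27 syn-aldol adduct
Product: 28 (2S,3R,8S,10Z)-2-{[(4-methoxybenzyl)oxy]methyl}-8,10-dimethyltridec-10-en-12-yne-1,3-diol
Conditions: LiBH4, H2O (1 equiv), Et2O, 0 °C
Reagents that add atoms: none
Why: Reductive auxiliary cleavage at the exocyclic imide carbonyl turns it into the C15 hydroxymethyl group without touching C13, the enyne or the PMB ether, and returns the oxazolidinone.

**Step 16**
Reactants: 28 diol
Product: 29 (3Z,6S,11R,12R)-11,13-bis[(tert-butyldimethylsilyl)oxy]-12-{[(4-methoxybenzyl)oxy]methyl}-4,6-dimethyltridec-3-en-1-yne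
Conditions: TBSOTf (2.5 equiv), 2,6-lutidine, CH2Cl2, −78 → 0 °C
Reagents that add atoms: tert-butyldimethylsilyl trifluoromethanesulfonate, CC(C)(C)[Si](C)(C)OS(=O)(=O)C(F)(F)F
Why: Silyl triflate with a hindered pyridine base silylates the primary and the hindered secondary hydroxyl in one operation, removes every acidic O–H before the organoaluminium step, and is too weakly basic to C-silylate the alkyne.

**Step 17**
Reactants: 29 (Z)-enyne with protected head; 30 trimethylaluminium; 31 ethyl chloroformate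
Product: 33 ethyl (2E,4Z,7S,12R,13R)-12,14-bis[(tert-butyldimethylsilyl)oxy]-13-{[(4-methoxybenzyl)oxy]methyl}-3,5,7-trimethyltetradeca-2,4-dienoate, via dienyl dimethylalane 32 (not isolated)
Conditions: Me3Al (4 equiv), Cp2ZrCl2 (0.5 equiv), CH2Cl2, 0 °C → rt, a few hours; then ClCO2Et (excess), 0 °C → rt; cold aq. K2CO3 quench
Reagents that add atoms: trimethylaluminium 30, C[Al](C)C; ethyl chloroformate 31, CCOC(=O)Cl
Why: Me3Al and Cp2ZrCl2 exchange methyl for chloride to give a polarised, cation-like methylzirconocene–aluminium pair that adds CH3 and metal across C2≡C3 through a four-centre syn transition state, after which zirconium-to-aluminium exchange releases dienylalane 32 and returns the zirconocene. The closest known reaction type is the zirconium-catalysed methylalumination of terminal alkynes and conjugated enynes with direct chloroformate trapping of the alkenylalane. Regioselectivity (methyl to internal C3, metal to terminal C2) follows from the steric bias of a monosubstituted alkyne, and chemoselectivity follows from the inertness of the trisubstituted C4=C5 alkene to carbometalation. Acylation of the sp2 C–Al bond by 31 goes with retention, so the C3 methyl and C1 end up cis (2E); the step makes the C3–CH3 and C1–C2 bonds, closes no ring and creates no stereocentre. The selectivity still needed is retention of the 4Z geometry and survival of both silyl ethers and the PMB ether in a Lewis acidic medium, which excess Me3Al (to saturate the ether oxygens), a short time at or below ambient temperature and a cold basic quench should secure.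

**Step 18**
Reactants: 33 (2E,4Z)-dienoate
Product: 34 ethyl (2E,4S,5R,7S,12R,13R)-12,14-bis[(tert-butyldimethylsilyl)oxy]-4,5-epoxy-13-{[(4-methoxybenzyl)oxy]methyl}-3,5,7-trimethyltetradec-2-enoate
Conditions: 1,2:4,5-di-O-isopropylidene-β-L-erythro-2,3-hexodiulo-2,6-pyranose (30–50 mol %), 2KHSO5·KHSO4·K2SO4, K2CO3, Bu4NHSO4 (cat.), MeCN/CH2(OMe)2/aq. Na2B4O7–Na2H2EDTA buffer (pH about 10.5), −5 → 0 °C
Reagents that add atoms: potassium peroxymonosulfate, [K+].[O-]S(=O)(=O)OO
Why: In this Shi epoxidation the electrophilic chiral dioxirane takes the distal, electron-richer C4=C5 alkene of the dienoate and transfers oxygen stereospecifically syn (so C3 and C6 stay cis on the oxirane), and the spiro transition-state model, with C4–H in the congested quadrant, predicts 4R,5S for the D-fructose ketone, hence the L-series ketone is used for 4S,5R.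

**Step 19**
Reactants: 34 epoxy enoate
Product: 35 ethyl (2E,4S,5R,7S,12R,13R)-12-[(tert-butyldimethylsilyl)oxy]-13-{[(tert-butyldimethylsilyl)oxy]methyl}-4,5-epoxy-14-hydroxy-3,5,7-trimethyltetradec-2-enoate
Conditions: DDQ, CH2Cl2/aq. NaH2PO4–Na2HPO4 buffer (pH 7), 0 °C; used without delay
Reagents that add atoms: none
Why: Oxidative PMB cleavage by hydride abstraction from the electron-rich benzylic position runs at neutral pH, which protects the trisubstituted epoxide and avoids base-induced silyl migration between the C15 and C14 oxygens that would scramble C13.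

**Step 20**
Reactants: 35 primary alcohol
Product: 36 (2E,4S,5R,7S,12R,13R)-12-[(tert-butyldimethylsilyl)oxy]-13-{[(tert-butyldimethylsilyl)oxy]methyl}-4,5-epoxy-3,5,7-trimethyltetradec-2-enedioic acid 1-ethyl ester
Conditions: 2,2,6,6-tetramethylpiperidin-1-oxyl (TEMPO, cat.), NaClO2, NaOCl (cat.), MeCN/aq. NaH2PO4–Na2HPO4 buffer (pH 6.7), rt → 35 °C
Reagents that add atoms: sodium chlorite, [Na+].[O-]Cl=O
Why: The TEMPO/chlorite oxidation takes C14 to the acid in one flask and consumes the epimerisable, elimination-prone aldehyde as it forms, at a pH that the epoxide and silyl ethers tolerate, with no electron-rich alkene left to be chlorinated.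

**Step 21**
Reactants: 36 bis-silyl acid
Product: 37 (2E,4S,5R,7S,12R,13R)-4,5-epoxy-12-hydroxy-13-(hydroxymethyl)-3,5,7-trimethyltetradec-2-enedioic acid 1-ethyl ester
Conditions: Bu4NF (excess), THF, 0 °C → rt; pH 4 buffer work-up
Reagents that add atoms: none
Why: Fluoride desilylation removes both TBS groups under non-acidic conditions that spare the acid-sensitive epoxide, and the C14 carboxylate is inert to epimerisation and retro-aldol cleavage.

**Step 22**
Reactants: 37 dihydroxy acid ethyl ester
Product: 38 (2E,4S,5R,7S,12R,13R)-4,5-epoxy-12-hydroxy-13-(hydroxymethyl)-3,5,7-trimethyltetradec-2-enedioic acid (target)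
Conditions: LiOH, THF/EtOH/H2O, rt → 40 °C; then cold 0.5 M HCl to pH 3–4, EtOAc extraction
Reagents that add atoms: lithium hydroxide, [Li+].[OH-]
Why: Saponification by acyl–oxygen cleavage frees C1, the trisubstituted epoxide resists hydroxide at this temperature, and the 2E geometry holds C1 away from C4 and C5 so that no lactone can form on acidification.

**Compound list**
1 | but-2-yn-1-ol | CC#CCO | starting material
2 | sodium 2,2-bis(2-methoxyethoxy)-3-methyl-2,5-dihydro-1,2-oxaluminol-2-uide (cyclic alkenylaluminate) | CC1=CCO[Al-]1(OCCOC)OCCOC.[Na+] | intermediate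
3 | (Z)-3-iodobut-2-en-1-ol | OC/C=C(/C)I | intermediate
4 | (Z)-tert-butyl[(3-iodobut-2-en-1-yl)oxy]dimethylsilane | CC(C)(C)[Si](C)(C)OC/C=C(/C)I | intermediate
5 | methyl (R)-3-hydroxy-2-methylpropanoate | OC[C@@H](C)C(=O)OC | starting material
6 | methyl (S)-3-iodo-2-methylpropanoate | IC[C@@H](C)C(=O)OC | intermediate
7 | [(2S)-3-methoxy-2-methyl-3-oxopropyl]zinc iodide | I[Zn]C[C@@H](C)C(=O)OC | intermediate
8 | methyl (2R,4Z)-6-[(tert-butyldimethylsilyl)oxy]-2,4-dimethylhex-4-enoate | CC(C)(C)[Si](C)(C)OC/C=C(/C)C[C@@H](C)C(=O)OC | intermediate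
9 | (2R,4Z)-6-[(tert-butyldimethylsilyl)oxy]-2,4-dimethylhex-4-en-1-ol | CC(C)(C)[Si](C)(C)OC/C=C(/C)C[C@@H](C)CO | intermediate
10 | (2R,4Z)-6-[(tert-butyldimethylsilyl)oxy]-2,4-dimethylhex-4-en-1-yl 4-methylbenzenesulfonate | CC(C)(C)[Si](C)(C)OC/C=C(/C)C[C@@H](C)COS(=O)(=O)c1ccc(C)cc1 | intermediate
11 | 2-(3-chloropropyl)-1,3-dioxolane | ClCCCC1OCCO1 | starting material
12 | [3-(1,3-dioxolan-2-yl)propyl]magnesium chloride | Cl[Mg]CCCC1OCCO1 | intermediate
13 | tert-butyl{[(2Z,5S)-9-(1,3-dioxolan-2-yl)-3,5-dimethylnon-2-en-1-yl]oxy}dimethylsilane | CC(C)(C)[Si](C)(C)OC/C=C(/C)C[C@@H](C)CCCCC1OCCO1 | intermediate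
14 | (2Z,5S)-9-(1,3-dioxolan-2-yl)-3,5-dimethylnon-2-en-1-ol | OC/C=C(/C)C[C@@H](C)CCCCC1OCCO1 | intermediate
15 | (2Z,5S)-9-(1,3-dioxolan-2-yl)-3,5-dimethylnon-2-enal | O=C/C=C(/C)C[C@@H](C)CCCCC1OCCO1 | intermediate
16 | (trimethylsilyl)diazomethane | C[Si](C)(C)C=[N+]=[N-] | starting material
17 | lithio(trimethylsilyl)diazomethane | [Li]C(=[N+]=[N-])[Si](C)(C)C | intermediate
18 | 2-[(5S,7Z)-5,7-dimethyldec-7-en-9-yn-1-yl]-1,3-dioxolane | C#C/C=C(/C)C[C@@H](C)CCCCC1OCCO1 | intermediate
19 | (6S,8Z)-6,8-dimethylundec-8-en-10-ynal | C#C/C=C(/C)C[C@@H](C)CCCCC=O | intermediate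
20 | 3-[(4-methoxybenzyl)oxy]propan-1-ol | OCCCOCc1ccc(OC)cc1 | starting material
21 | 3-[(4-methoxybenzyl)oxy]propanoic acid | OC(=O)CCOCc1ccc(OC)cc1 | intermediate
22 | (S)-4-benzyloxazolidin-2-one | O=C1N[C@@H](Cc2ccccc2)CO1 | starting material
23 | 3-[(4-methoxybenzyl)oxy]propanoic pivalic anhydride | CC(C)(C)C(=O)OC(=O)CCOCc1ccc(OC)cc1 | intermediate
24 | (S)-4-benzyl-3-{3-[(4-methoxybenzyl)oxy]propanoyl}oxazolidin-2-one | O=C(CCOCc1ccc(OC)cc1)N1C(=O)OC[C@@H]1Cc1ccccc1 | intermediate
25 | Z-dibutylboron enolate of 24 | CCCCB(CCCC)O/C(=C\COCc1ccc(OC)cc1)N1C(=O)OC[C@@H]1Cc1ccccc1 | intermediate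
26 | dibutylboron aldolate of 27 | C#C/C=C(/C)C[C@@H](C)CCCC[C@@H](OB(CCCC)CCCC)[C@@H](C(=O)N1C(=O)OC[C@@H]1Cc1ccccc1)COCc1ccc(OC)cc1 | intermediate
27 | (4S)-4-benzyl-3-[(2S,3R,8S,10Z)-3-hydroxy-2-{[(4-methoxybenzyl)oxy]methyl}-8,10-dimethyltridec-10-en-12-ynoyl]oxazolidin-2-one | C#C/C=C(/C)C[C@@H](C)CCCC[C@@H](O)[C@@H](C(=O)N1C(=O)OC[C@@H]1Cc1ccccc1)COCc1ccc(OC)cc1 | intermediate
28 | (2S,3R,8S,10Z)-2-{[(4-methoxybenzyl)oxy]methyl}-8,10-dimethyltridec-10-en-12-yne-1,3-diol | C#C/C=C(/C)C[C@@H](C)CCCC[C@@H](O)[C@@H](CO)COCc1ccc(OC)cc1 | intermediate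
29 | (3Z,6S,11R,12R)-11,13-bis[(tert-butyldimethylsilyl)oxy]-12-{[(4-methoxybenzyl)oxy]methyl}-4,6-dimethyltridec-3-en-1-yne | C#C/C=C(/C)C[C@@H](C)CCCC[C@@H](O[Si](C)(C)C(C)(C)C)[C@@H](CO[Si](C)(C)C(C)(C)C)COCc1ccc(OC)cc1 | intermediate
30 | trimethylaluminium | C[Al](C)C | starting material
31 | ethyl chloroformate | CCOC(=O)Cl | starting material
32 | (1E,3Z)-dienyl dimethylalane (Al on C2, new CH3 on C3, cis to each other) | C/C(=C\[Al](C)C)/C=C(/C)C[C@@H](C)CCCC[C@@H](O[Si](C)(C)C(C)(C)C)[C@@H](CO[Si](C)(C)C(C)(C)C)COCc1ccc(OC)cc1 | intermediate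
33 | ethyl (2E,4Z,7S,12R,13R)-12,14-bis[(tert-butyldimethylsilyl)oxy]-13-{[(4-methoxybenzyl)oxy]methyl}-3,5,7-trimethyltetradeca-2,4-dienoate | C/C(=C\C(=O)OCC)/C=C(/C)C[C@@H](C)CCCC[C@@H](O[Si](C)(C)C(C)(C)C)[C@@H](CO[Si](C)(C)C(C)(C)C)COCc1ccc(OC)cc1 | intermediate
34 | ethyl (2E,4S,5R,7S,12R,13R)-12,14-bis[(tert-butyldimethylsilyl)oxy]-4,5-epoxy-13-{[(4-methoxybenzyl)oxy]methyl}-3,5,7-trimethyltetradec-2-enoate | C/C(=C\C(=O)OCC)[C@@H]1O[C@]1(C)C[C@@H](C)CCCC[C@@H](O[Si](C)(C)C(C)(C)C)[C@@H](CO[Si](C)(C)C(C)(C)C)COCc1ccc(OC)cc1 | intermediate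
35 | ethyl (2E,4S,5R,7S,12R,13R)-12-[(tert-butyldimethylsilyl)oxy]-13-{[(tert-butyldimethylsilyl)oxy]methyl}-4,5-epoxy-14-hydroxy-3,5,7-trimethyltetradec-2-enoate | C/C(=C\C(=O)OCC)[C@@H]1O[C@]1(C)C[C@@H](C)CCCC[C@@H](O[Si](C)(C)C(C)(C)C)[C@@H](CO[Si](C)(C)C(C)(C)C)CO | intermediate
36 | (2E,4S,5R,7S,12R,13R)-12-[(tert-butyldimethylsilyl)oxy]-13-{[(tert-butyldimethylsilyl)oxy]methyl}-4,5-epoxy-3,5,7-trimethyltetradec-2-enedioic acid 1-ethyl ester | C/C(=C\C(=O)OCC)[C@@H]1O[C@]1(C)C[C@@H](C)CCCC[C@@H](O[Si](C)(C)C(C)(C)C)[C@@H](CO[Si](C)(C)C(C)(C)C)C(=O)O | intermediate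
37 | (2E,4S,5R,7S,12R,13R)-4,5-epoxy-12-hydroxy-13-(hydroxymethyl)-3,5,7-trimethyltetradec-2-enedioic acid 1-ethyl ester | C/C(=C\C(=O)OCC)[C@@H]1O[C@]1(C)C[C@@H](C)CCCC[C@@H](O)[C@@H](CO)C(=O)O | intermediate
38 | (2E,4S,5R,7S,12R,13R)-4,5-epoxy-12-hydroxy-13-(hydroxymethyl)-3,5,7-trimethyltetradec-2-enedioic acid | C/C(=C\C(=O)O)[C@@H]1O[C@]1(C)C[C@@H](C)CCCC[C@@H](O)[C@@H](CO)C(=O)O | target

**Step count**
Total step count: 22.
Longest linear sequence: 19 steps, from but-2-yn-1-ol 1 through steps 1, 2, 4–11 and 14–22. The Roche-ester line has 18 steps and the imide branch adds 2.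

**Steps most likely to fail**

1. Step 18.
 - Risk: facial discrimination may be poor. In this 4Z alkene the long C6 chain, not the methyl group, lies cis to the twisted C3 alkenyl substituent, so the spiro and planar approaches of the dioxirane may come close in energy.
 - Fallback: catalyst control is given up in favour of separation. Setting out from 33, m-CPBA buffered with NaHCO3 (CH2Cl2, 0 °C) should still choose the electron-richer C4=C5 alkene and add oxygen stereospecifically syn to either face. This would give 34 together with the (4R,5S)-epoxide diastereomer F1.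
 - Because C7, C12 and C13 make the two products diastereomers, they would be parted by preparative HPLC. The route is rejoined at 34.

2. Step 17.
 - Risk: acylation of the hindered dienylalane may be slow. Prolonged contact with the chloroaluminium species and the chloroformate could then erode the 4Z geometry or cleave the PMB ether.
 - Fallback: the two bond formations are separated. Setting out from 29, the same methylalumination gives 32, which is quenched with I2 in THF at −30 °C (a fast, retentive iodinolysis) to give the (1E,3Z)-dienyl iodide F2, which is isolated.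
 - Palladium-catalysed ethoxycarbonylation of F2 (CO at 1 atm, EtOH, Et3N, PdCl2(PPh3)2, DMF, 50 °C) then forms C1–C2 with retention under non-Lewis-acidic conditions. The route is rejoined at 33.

3. Step 10.
 - Risk: the Z-enal may isomerise to the E-enal through reversible conjugate addition, or the lithiated diazo reagent may add 1,4, before the alkyne is formed.
 - Fallback: the carbene route is replaced by olefination and elimination (Corey–Fuchs sequence). Setting out from 15, CBr4/PPh3 with Et3N (CH2Cl2, 0 °C) should give the 1,1-dibromodiene F3 under essentially neutral conditions.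
 - n-BuLi (2 equiv, THF, −78 °C) followed by aqueous NH4Cl converts F3 into the terminal alkyne by elimination and bromine–lithium exchange. The route is rejoined at 18.

**Further compounds**
F1 | step 18 | ethyl (2E,4R,5S,7S,12R,13R)-12,14-bis[(tert-butyldimethylsilyl)oxy]-4,5-epoxy-13-{[(4-methoxybenzyl)oxy]methyl}-3,5,7-trimethyltetradec-2-enoate | C/C(=C\C(=O)OCC)[C@H]1O[C@@]1(C)C[C@@H](C)CCCC[C@@H](O[Si](C)(C)C(C)(C)C)[C@@H](CO[Si](C)(C)C(C)(C)C)COCc1ccc(OC)cc1
F2 | step 17 | (1E,3Z,6S,11R,12R)-11,13-bis[(tert-butyldimethylsilyl)oxy]-1-iodo-12-{[(4-methoxybenzyl)oxy]methyl}-2,4,6-trimethyltrideca-1,3-diene | C/C(=C\I)/C=C(/C)C[C@@H](C)CCCC[C@@H](O[Si](C)(C)C(C)(C)C)[C@@H](CO[Si](C)(C)C(C)(C)C)COCc1ccc(OC)cc1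
F3 | step 10 | 2-[(5S,7Z)-10,10-dibromo-5,7-dimethyldeca-7,9-dien-1-yl]-1,3-dioxolane | BrC(Br)=C/C=C(/C)C[C@@H](C)CCCCC1OCCO1
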